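Read the flask at 4.0 min knowing that this time is late: the north-west run is flat from 1.00 min and the north run from 1.50 min, so predict a plateau, not a rate.

| flask | solid substrate | solid reagent | remark | time |
|---|---|---|---|---|
| north-west | 14 mM | 1 equiv | run made earlier |  |
| north | 14 mM | 1.5 equiv | run made earlier |  |
| east | 7 mM | 2 equiv | run made earlier |  |
| flask | 14 mM | 2.00 equiv |  | 4.0 min |

- north-west (time / min: product / %): 0.333: 8.2; 0.667: 16.8; 1.00: 19.9; 2.00: 19.6; 4.00: 18.7
- north (time / min: product / %): 0.833: 20.9; 1.50: 29.2; 2.50: 28.3; 3.00: 28.9; 4.00: 29.2
- east (time / min: product / %): 0.333: 14.0; 1.00: 36.1; 2.00: 35.6; 3.00: 36.2; 4.00: 36.7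

(each reading ± 0.5 percentage points)

- solid, in amounts per volume of the solution: solid substrate, solid reagent
- at the start none of the solid substrate is in solution
- at the start none of the solid reagent is in solution

* product at 4.0 min, in percent of the solid substrate charged
* the change that raises the amount of product at 4.0 min, in percent of the solid substrate charged most ("none" if none brings more than 2 percentage points) (theta / delta / beta / eta / none)
* amount of product at 4.0 min, in percent of the solid substrate charged, after beta

- theta: doubling the dissolution coefficient of the solid substrate, all else as stated
- delta: doubling the solubility of the solid substrate, all else as stated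
- beta: doubling the solubility of the solid reagent, all else as stated
- eta: doubling the dissolution coefficient of the solid reagent, all else as stated

Divide each plateau, read at 4.0 min, by the equivalents of solid reagent charged. The north-west run gives 18.7% and the north run 19.5%. The east run, with half the solid substrate, gives 18.4%. Take the mean of the two runs at the flask's substrate charge:

φ = c(product, plateau) / c(solid reagent, charged) = 19.1%

Call φ the capture share: the chance that one molecule of reagent charged ends in product. My reckoning for the flask follows:

product = φ × equivalents = 38.2%

To gain product at a fixed charge, raise φ. A reagent molecule in solution either meets dissolved substrate or is lost, so I pick delta, which puts more substrate in solution, and expect beta to bring reagent faster without raising φ.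

The forecast gives 38%, delta and 36% after beta, holding that with delta “the captured share rises”.

This flask gives 39.1%; delta adds 18 percentage points, and beta yields 36.2%.

    solid substrate ⇌ dissolved substrate, rate k1*(cs1 - [dissolved substrate]) while solid is left; crystals form when [dissolved substrate] > cs1 (solubility = 6.00 mM, k = 0.190 s⁻¹)
    dissolved substrate + coupling partner → product (k = 18.0 M⁻¹ s⁻¹)
    solid reagent ⇌ coupling partner, rate k3*(cs3 - [coupling partner]) while solid is left; crystals form when [coupling partner] > cs3 (solubility = 9.40 mM, k = 0.0370 s⁻¹)
    coupling partner → decomposed reagent (k = 0.400 s⁻¹)

Here φ is a fork. At 0.400 min in this flask, dissolved substrate stands at 40.1% of the charge, and the coupling partner has a half-life of 1.7 s by decomposition alone. At that moment the chance that a molecule of coupling partner couples rather than decomposes is 20.1%; the share of this flask over its whole run is 19.6%. Decomposition is the main reason for the shortfall: the run without it gives 100%, not 39.1%.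

With 3.40 equiv of solid reagent, φ gives 64.9%; that flask gives 66.9%.

The runs stem from a simulated flask with made-up constants, noise included.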